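**Strategy**

Ring carbon C4 of the oxolane (O1, C2 carrying the 3,4-dimethoxyphenyl group, C3 carrying C9, C4, C5) is flanked by two oxygen-bearing one-carbon units, the ring methylene C5 and the exocyclic carbonyl carbon C7'. Together with C4 and one oxygen they map onto a symmetric oxetan-3-yl group. The route therefore rests on the O1–C5 disconnection. Under Lewis acid catalysis the C2 hydroxyl of an anti β-hydroxy ester, ethyl (2S,3R)-3-(3,4-dimethoxyphenyl)-3-hydroxy-2-(oxetan-3-yl)propanoate, opens one oxetane methylene. In a single operation this closes the oxolane, sets C4 and releases C7' as a primary alcohol for later arylation. An enzymatic dynamic kinetic resolution supplies the precursor.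

Key step: step 3

Remark: ring atoms are numbered O1, C2 (aryl-bearing), C3 (bearing C9), C4 (bearing C7'), C5 throughout; ethyl 2-(oxetan-3-yl)acetate is taken as a catalogue building block; the carbinol carbon C7' made in step 5 is carried as a mixture of epimers because step 7 removes it as a stereocentre.

**Route**

Step 1
Reactants: 1 ethyl 2-(oxetan-3-yl)acetate; 2 3,4-dimethoxybenzoyl chloride
Product: 3 ethyl 3-(3,4-dimethoxyphenyl)-2-(oxetan-3-yl)-3-oxopropanoate (racemic, α-centre labile)
Conditions: LiN(SiMe3)2 (2.2 equiv), THF, −78 °C; then 2, −78 → −40 °C; aq. NH4Cl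
Reagents that add atoms: none
Why: Crossed Claisen-type C-acylation of the lithium ester enolate by the aroyl chloride should give the β-keto ester, the second equivalent of base converting the more acidic product into its enolate at once so that over-acylation stops, while the oxetane is inert to amide base at low temperature.

Step 2
Reactants: 3 ethyl 3-(3,4-dimethoxyphenyl)-2-(oxetan-3-yl)-3-oxopropanoate
Product: 4 ethyl (2S,3R)-3-(3,4-dimethoxyphenyl)-3-hydroxy-2-(oxetan-3-yl)propanoate (anti)
Conditions: anti-selective NADPH-dependent ketoreductase (panel-selected), NADP+ (cat.), i-PrOH, KH2PO4/K2HPO4 buffer pH 7.0, DMSO (5% v/v), 30 °C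
Reagents that add atoms: none
Why: Ketoreductase-catalysed dynamic kinetic resolution: the proton between the two carbonyls exchanges through the enol faster than hydride transfer at neutral pH, the enzyme accepts only the (2S)-keto ester and delivers hydride to one carbonyl face to give the (3R)-carbinol, so both stereocentres of the anti isomer are set by the enzyme while i-PrOH recycles the cofactor.

Step 3
Reactants: 4 ethyl (2S,3R)-3-(3,4-dimethoxyphenyl)-3-hydroxy-2-(oxetan-3-yl)propanoate
Product: 5 ethyl (2R,3S,4R)-2-(3,4-dimethoxyphenyl)-4-(hydroxymethyl)oxolane-3-carboxylate (aryl and ester cis, ester and CH2OH trans)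
Conditions: Sc(OTf)3 (5 mol%), 4 Å MS, CH2Cl2, −30 → 0 °C; then Et3N
Reagents that add atoms: none
Why: Sc(OTf)3 binds the oxetane oxygen, the most Lewis-basic site, and the C2 hydroxyl displaces it from one ring CH2 in an intramolecular SN2 reaction, after which proton transfer frees the C7' primary alcohol and returns the catalyst; release of the four-membered-ring strain makes the etherification irreversible. The closest known reaction type is the acid-catalysed intramolecular alcoholysis of 3-substituted oxetanes to 3-(hydroxymethyl)tetrahydrofurans, which is also known in desymmetrising form. The oxolane ring (O1, C2, C3, C4, C5) closes in the 5-exo-tet mode. The new stereocentre C4 arises from the choice between the two diastereotopic oxetane methylenes and is controlled by the neighbouring stereocentre C3: attack on the methylene that leaves the remaining CH2O arm trans to the ester avoids the crowding of three contiguous cis substituents in the competing transition state. The C2–O bond and C3–H are not touched, so the anti relationship of 4 is carried over as the 2,3-cis relationship of the ring. The step needs oxetane activation to outrun ionisation of the electron-rich benzylic C2–OH, and the hydroxyl to outcompete the ester carbonyl as nucleophile; the first is secured by the inductively withdrawing ester on the adjacent carbon together with low temperature, the second by the higher nucleophilicity of the alcohol and the fact that an ethyl ester would have to dealkylate before a lactone could form.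

Step 4
Reactants: 5 ethyl (2R,3S,4R)-2-(3,4-dimethoxyphenyl)-4-(hydroxymethyl)oxolane-3-carboxylate
Product: 6 ethyl (2R,3S,4S)-2-(3,4-dimethoxyphenyl)-4-formyloxolane-3-carboxylate
Conditions: Dess–Martin periodinane, pyridine, CH2Cl2, 0 °C → rt
Reagents that add atoms: none
Why: Dess–Martin oxidation should stop cleanly at the aldehyde under buffered, near-neutral conditions, so that C3 and the now enolisable C4 keep their configuration; the aldehyde is used at once.

Step 5
Reactants: 6 ethyl (2R,3S,4S)-2-(3,4-dimethoxyphenyl)-4-formyloxolane-3-carboxylate; 7 5-bromo-1,2,3-trimethoxybenzene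
Product: 9 ethyl (2R,3S,4S)-2-(3,4-dimethoxyphenyl)-4-[hydroxy(3,4,5-trimethoxyphenyl)methyl]oxolane-3-carboxylate (both C7' carbinol epimers), via 3,4,5-trimethoxyphenylmagnesium bromide 8 (not isolated)
Conditions: 7, Mg turnings, THF, rt → 40 °C; then 6 (Grignard 1.2 equiv), THF, −78 °C; aq. NH4Cl
Reagents that add atoms: none
Why: Grignard 1,2-addition: at −78 °C the aryl nucleophile should add to the aldehyde far faster than it attacks or deprotonates the hindered ethyl ester, and the new carbinol centre is formed without useful control and deliberately left as a mixture because step 7 flattens it.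

Step 6
Reactants: 9 ethyl (2R,3S,4S)-2-(3,4-dimethoxyphenyl)-4-[hydroxy(3,4,5-trimethoxyphenyl)methyl]oxolane-3-carboxylate
Product: 10 [(3S,4R,5R)-5-(3,4-dimethoxyphenyl)-4-(hydroxymethyl)oxolan-3-yl](3,4,5-trimethoxyphenyl)methanol (both C7' carbinol epimers)
Conditions: LiBH4, THF, 0 °C → rt; aq. NH4Cl
Reagents that add atoms: none
Why: Hydride reduction of the ester by LiBH4 should convert CO2Et into the C9 primary alcohol without touching the aryl ethers, the oxolane or any ring stereocentre, and C3 ceases to be enolisable at this point.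

Step 7
Reactants: 10 [(3S,4R,5R)-5-(3,4-dimethoxyphenyl)-4-(hydroxymethyl)oxolan-3-yl](3,4,5-trimethoxyphenyl)methanol
Product: 11 [(3S,4R,5R)-5-(3,4-dimethoxyphenyl)-4-(hydroxymethyl)oxolan-3-yl](3,4,5-trimethoxyphenyl)methanone (target, 2R,3R,4S in route numbering)
Conditions: activated MnO2, CH2Cl2, rt
Reagents that add atoms: none
Why: MnO2 oxidation is selective for benzylic alcohols, so the C7' carbinol should become the aryl ketone while the saturated primary alcohol C9 is left alone, and the neutral heterogeneous conditions do not disturb C4, which already sits trans to the C3 substituent.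

**Compound list**

1 | ethyl 2-(oxetan-3-yl)acetate | CCOC(=O)CC1COC1 | starting material
2 | 3,4-dimethoxybenzoyl chloride | COc1ccc(C(Cl)=O)cc1OC | starting material
3 | ethyl 3-(3,4-dimethoxyphenyl)-2-(oxetan-3-yl)-3-oxopropanoate (racemic) | CCOC(=O)C(C1COC1)C(=O)c1ccc(OC)c(OC)c1 | intermediate
4 | ethyl (2S,3R)-3-(3,4-dimethoxyphenyl)-3-hydroxy-2-(oxetan-3-yl)propanoate (anti) | COc1ccc([C@H](O)[C@@H](C(=O)OCC)C2COC2)cc1OC | intermediate
5 | ethyl (2R,3S,4R)-2-(3,4-dimethoxyphenyl)-4-(hydroxymethyl)oxolane-3-carboxylate | COc1ccc([C@@H]2OC[C@@H](CO)[C@@H]2C(=O)OCC)cc1OC | intermediate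
6 | ethyl (2R,3S,4S)-2-(3,4-dimethoxyphenyl)-4-formyloxolane-3-carboxylate | COc1ccc([C@@H]2OC[C@@H](C=O)[C@@H]2C(=O)OCC)cc1OC | intermediate
7 | 5-bromo-1,2,3-trimethoxybenzene | COc1cc(Br)cc(OC)c1OC | starting material
8 | 3,4,5-trimethoxyphenylmagnesium bromide | COc1cc([Mg]Br)cc(OC)c1OC | intermediate
9 | ethyl (2R,3S,4S)-2-(3,4-dimethoxyphenyl)-4-[hydroxy(3,4,5-trimethoxyphenyl)methyl]oxolane-3-carboxylate, both epimers at C7' | COc1ccc([C@@H]2OC[C@@H](C(O)c3cc(OC)c(OC)c(OC)c3)[C@@H]2C(=O)OCC)cc1OC | intermediate
10 | [(3S,4R,5R)-5-(3,4-dimethoxyphenyl)-4-(hydroxymethyl)oxolan-3-yl](3,4,5-trimethoxyphenyl)methanol, both epimers at C7' | COc1ccc([C@@H]2OC[C@@H](C(O)c3cc(OC)c(OC)c(OC)c3)[C@@H]2CO)cc1OC | intermediate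
11 | [(3S,4R,5R)-5-(3,4-dimethoxyphenyl)-4-(hydroxymethyl)oxolan-3-yl](3,4,5-trimethoxyphenyl)methanone (CNP0271206.1) | COc1ccc([C@@H]2OC[C@@H](C(=O)c3cc(OC)c(OC)c(OC)c3)[C@@H]2CO)cc1OC | target

**Step count and risks**

Total step count: 7. Longest linear sequence: 7 steps (1 → 3 → 4 → 5 → 6 → 9 → 10 → 11).

Steps most likely to fail:

1. Step 3. The cyclisation may discriminate poorly between the two oxetane methylenes, so that C4 is formed as a mixture. The fallback gives up kinetic control at C4 and sets it by equilibration. It sets out from 4: the cyclisation mixture of 5 and its C4 epimer, ethyl (2R,3S,4S)-2-(3,4-dimethoxyphenyl)-4-(hydroxymethyl)oxolane-3-carboxylate F1, is oxidised as a whole with Dess–Martin periodinane. This should give 6 together with the all-cis aldehyde ethyl (2R,3S,4R)-2-(3,4-dimethoxyphenyl)-4-formyloxolane-3-carboxylate F2. Brief treatment with catalytic DBU in CH2Cl2 at 0 °C should then epimerise only the aldehyde α-carbon, since the ester α-proton at C3 is far less acidic, and drain the crowded all-cis isomer into the 3,4-trans aldehyde. The route is rejoined at 6.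

2. Step 2. The enzyme panel may not accept the α-branched aryl keto ester, or racemisation of the bulky substrate may be too slow, which would show as stalled conversion or loss of anti selectivity. The fallback replaces biocatalysis by substrate-controlled reduction and a physical resolution. From 3, Felkin–Anh-controlled reduction with LiEt3BH in the presence of non-chelating CeCl3 (THF, −78 °C) should give the racemic anti hydroxy ester, that is 4 together with its enantiomer ethyl (2R,3S)-3-(3,4-dimethoxyphenyl)-3-hydroxy-2-(oxetan-3-yl)propanoate F3. Preparative chromatography on a chiral stationary phase (supercritical CO2/MeOH) returns 4, where the route is rejoined.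

3. Step 5. The basic Grignard reagent may enolise the aldehyde, leading to epimerisation at C4 or β-elimination of the ring oxygen, or may attack the ester. The fallback moves the C7'–aryl bond formation to a neutral acyl cross-coupling. From 5, oxidation with TEMPO (cat.) and PhI(OAc)2 in MeCN/H2O should give (3S,4S,5R)-5-(3,4-dimethoxyphenyl)-4-(ethoxycarbonyl)oxolane-3-carboxylic acid F4. Coupling with EtSH (EDCI, DMAP, CH2Cl2) should give ethyl (2R,3S,4S)-2-(3,4-dimethoxyphenyl)-4-[(ethylsulfanyl)carbonyl]oxolane-3-carboxylate F5. Liebeskind–Srogl coupling with 3,4,5-trimethoxyphenylboronic acid (Pd2(dba)3 as zerovalent palladium source, tris(2-furyl)phosphine, copper thiophene-2-carboxylate Cu(O2C-2-C4H3S) of monovalent copper, THF, 50 °C) should give ethyl (2R,3S,4S)-2-(3,4-dimethoxyphenyl)-4-(3,4,5-trimethoxybenzoyl)oxolane-3-carboxylate F6. LiBH4 in THF then reduces ketone and ester together, and the route is rejoined at diol 10.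

Further compounds
F1 | step 3 | ethyl (2R,3S,4S)-2-(3,4-dimethoxyphenyl)-4-(hydroxymethyl)oxolane-3-carboxylate | COc1ccc([C@@H]2OC[C@H](CO)[C@@H]2C(=O)OCC)cc1OC
F2 | step 3 | ethyl (2R,3S,4R)-2-(3,4-dimethoxyphenyl)-4-formyloxolane-3-carboxylate | COc1ccc([C@@H]2OC[C@H](C=O)[C@@H]2C(=O)OCC)cc1OC
F3 | step 2 | ethyl (2R,3S)-3-(3,4-dimethoxyphenyl)-3-hydroxy-2-(oxetan-3-yl)propanoate | COc1ccc([C@@H](O)[C@H](C(=O)OCC)C2COC2)cc1OC
F4 | step 5 | (3S,4S,5R)-5-(3,4-dimethoxyphenyl)-4-(ethoxycarbonyl)oxolane-3-carboxylic acid | COc1ccc([C@@H]2OC[C@@H](C(=O)O)[C@@H]2C(=O)OCC)cc1OC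
F5 | step 5 | ethyl (2R,3S,4S)-2-(3,4-dimethoxyphenyl)-4-[(ethylsulfanyl)carbonyl]oxolane-3-carboxylate | COc1ccc([C@@H]2OC[C@@H](C(=O)SCC)[C@@H]2C(=O)OCC)cc1OC
F6 | step 5 | ethyl (2R,3S,4S)-2-(3,4-dimethoxyphenyl)-4-(3,4,5-trimethoxybenzoyl)oxolane-3-carboxylate | COc1ccc([C@@H]2OC[C@@H](C(=O)c3cc(OC)c(OC)c(OC)c3)[C@@H]2C(=O)OCC)cc1OC
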